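Ring B (C5–C10) is cut at C9–C10 and C5–C6. This is possible because C4, the carbon that finally bears C15 and the C3=C4 double bond, can first be a ketone in ring A. C5 and C10 are then the α- and β-carbons of an enone. The four-carbon unit C6–C9, carrying O6 and the isopropyl group on C7, is a 1-siloxy-2-isopropylbutadiene. One enantioselective, Lewis acid catalysed Diels–Alder reaction of 3-methylcyclohex-2-enone with this diene forms both bonds, closes ring B and fixes quaternary C10. In the target H5, H6 and H7 all lie opposite the C10 methyl group, so each is later delivered to that open face: proton at C5, hydrogen at C7, hydride at C6.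

Key step: step 4

Convention: eudesmane numbering is used throughout; β is the face of the C10 methyl group (C14), α the opposite face.
Assumption: the (S)-diphenylprolinol-derived catalyst is taken to leave open the face of 3-methylcyclohex-2-enone that is Si at C2 and C3. If the sense of induction is the opposite, the (R)-catalyst is used and nothing else changes.

Step 1
Reactants: 1 isovaleraldehyde (3-methylbutanal)
Product: 2 (E)-N-cyclohexyl-3-methylbutan-1-imine
Conditions: CyNH2, Et2O, MgSO4, 0 °C → rt; distil
Reagents that add atoms: cyclohexylamine, NC1CCCCC1
Why: Imine condensation; masking 1 as its N-cyclohexyl imine makes it the only possible nucleophile in step 2 and so removes the self- and cross-condensation mixtures of an undirected aldol between two enolisable aldehydes.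

Step 2
Reactants: 2 (E)-N-cyclohexyl-3-methylbutan-1-imine; 3 acetaldehyde
Product: 6 (E)-2-isopropylbut-2-enal, via lithiated imine 4 (not isolated), via hydroxy imine 5 (not isolated)
Conditions: LDA, THF, 0 °C; 3, −78 °C; H2O; then aq. oxalic acid, reflux
Reagents that add atoms: water, O
Why: Directed aldol reaction through a metalloenamine: the preformed lithiated imine adds once to the more electrophilic acetaldehyde, and acid hydrolysis of the imine with loss of water gives the conjugated enal as the more stable E isomer (C4 methyl trans to CHO), a geometry that disappears anyway in step 3.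

Step 3
Reactants: 6 (E)-2-isopropylbut-2-enal
Product: 7 (1E)-1-(tert-butyldimethylsilyloxy)-2-isopropylbuta-1,3-diene (silyloxy group trans to the vinyl group)
Conditions: TBSOTf, Et3N, Et2O, 0 °C → rt
Reagents that add atoms: tert-butyldimethylsilyl triflate, CC(C)(C)[Si](C)(C)OS(=O)(=O)C(F)(F)F
Why: Soft vinylogous enolisation (silyl dienol ether formation): O-silylation of the s-trans enal and removal of a proton from the only γ-position, the C4 methyl group, should give the 1E-dienol ether as known for tiglic aldehyde, and any 1Z isomer cannot reach a reactive s-cis conformation and stays a spectator in step 4.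

Step 4
Reactants: 7 (1E)-1-(tert-butyldimethylsilyloxy)-2-isopropylbuta-1,3-diene; 8 3-methylcyclohex-2-en-1-one
Product: 9 (5R,6R,10R)-6-(tert-butyldimethylsilyloxy)-15-noreudesm-7-en-4-one (cis-fused, H5 β like the C10 methyl, 6α-silyloxy group cis to C4 on ring B, endo adduct)
Conditions: (S)-diphenylprolinol B-(o-tolyl)oxazaborolidine (20 mol %), AlBr3 (16 mol %), CH2Cl2, −40 → −20 °C; Et3N quench
Reagents that add atoms: none
Why: Proposed new method: the cationic boron Lewis acid binds the C4 carbonyl oxygen of 8 and lowers the enone LUMO, so that 7 adds in a strongly asynchronous [4+2] cycloaddition in which its unsubstituted terminus C9 (largest HOMO coefficient, vinylogous to the siloxy donor) bonds first to the β-carbon C10 and C6 then closes on C5; a fully stepwise vinylogous Mukaiyama–Michael addition followed by aldol closure would end in the same adduct. The closest known reactions are the achiral aluminium Lewis acid promoted Diels–Alder additions of silyloxydienes to 3-methylcyclohex-2-enone and the oxazaborolidinium-catalysed enantioselective additions to cyclohexenones without a β-substituent; new is their combination, enantiocontrol on a β-methyl enone with creation of a quaternary carbon. Ring B closes as a six-membered carbocycle by intermolecular [4+2] annulation, both bonds forming on one face of the ring A olefin (in the stepwise limit a 6-(enolexo)-exo-trig aldol). C10 is controlled by the catalyst, which covers the Re face of the enone so that C9 arrives on the Si face; C5 follows from suprafacial addition to the ring olefin (H5 cis to the C10 methyl, cis fusion); C6 follows from the 1E geometry of 7 and the endo position of the C4 carbonyl. The route needs only two selectivities from this step, the regiochemistry, which the 1-siloxy group secures against the weaker directing effect of the 2-alkyl group, and the face at C10, since C5 and C6 are set again in steps 9 and 11. The low reactivity of the β,β-disubstituted enone is met by the strongest activation mode of the catalyst, an electron-rich diene with a sterically free terminus and high concentration.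

Step 5
Reactants: 9 cis-fused adduct
Product: 11 6α-(tert-butyldimethylsilyloxy)-5βH-15-noreudesma-3,7-dien-4-yl triflate, via potassium enolate 10 (not isolated)
Conditions: KHMDS, THF, −78 °C; N-(5-chloro-2-pyridyl)triflimide, −78 → −40 °C; aq. NH4Cl
Reagents that add atoms: N-(5-chloro-2-pyridyl)bis(trifluoromethanesulfonimide), O=S(=O)(N(c1ccc(Cl)cn1)S(=O)(=O)C(F)(F)F)C(F)(F)F
Why: Kinetic enolate formation and O-sulfonylation: the bulky amide removes a proton from the open C3 methylene and not the C5 methine, which is tertiary and wedged between quaternary C10 and the silyloxy-bearing C6, so β-elimination of the silyloxy group is avoided and trapping at −78 °C fixes the position of the later C3=C4 olefin.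

Step 6
Reactants: 11 enol triflate
Product: 12 6α-(tert-butyldimethylsilyloxy)-5βH-eudesma-3,7-diene
Conditions: MeMgBr, Fe(acac)3 (10 mol %), THF/NMP, −30 → 0 °C
Reagents that add atoms: methylmagnesium bromide, C[Mg]Br
Why: Iron-catalysed Kumada-type cross-coupling of an alkenyl triflate with a methyl Grignard reagent replaces the triflate by C15 without moving the double bond, and the silyl ether and the C7=C8 olefin are inert.

Step 7
Reactants: 12 silyl ether
Product: 13 5βH-eudesma-3,7-dien-6α-ol
Conditions: TBAF, THF, rt → 45 °C
Reagents that add atoms: none
Why: Fluoride-induced silyl ether cleavage, for which 12 offers no base-sensitive group.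

Step 8
Reactants: 13 allylic alcohol
Product: 14 (5S,10R)-5βH-eudesma-3,7-dien-6-one (cis-fused)
Conditions: Dess–Martin periodinane, CH2Cl2, 0 °C → rt
Reagents that add atoms: none
Why: Dess–Martin oxidation of an allylic alcohol under nearly neutral conditions erases the C6 stereocentre on purpose and turns H5 into the most acidic proton of the molecule (α′ to the new enone and allylic to C3=C4).

Step 9
Reactants: 14 cis-fused dienone
Product: 16 (5R,10R)-5αH-eudesma-3,7-dien-6-one (trans-fused), via potassium trienolate 15 (not isolated)
Conditions: KHMDS, THF, −78 °C; inverse quench into AcOH/THF, −78 °C; pH 7 buffer; used without delay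
Reagents that add atoms: none
Why: Kinetic deprotonation and kinetic C-protonation of an extended enolate (the principle of deconjugative protonation): H5 is the α′-proton of the enone and is allylic as well, so it alone is removed, and the flat trienolate 15 takes up the proton at its α-carbon C5 rather than at C3 and on the face anti to the C10 methyl group, which stands perpendicular to the π-system next to C5, giving H5α and the trans ring fusion.

Step 10
Reactants: 16 trans-fused dienone
Product: 17 (5R,7S,10R)-eudesm-3-en-6-one (trans-fused, 7β-isopropyl)
Conditions: H2 (1 atm), 5 % Pd/C, EtOAc, 0 °C → rt, stopped after one equivalent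
Reagents that add atoms: none
Why: Chemoselective heterogeneous hydrogenation: on palladium a conjugated C=C is taken up well before an isolated, hindered trisubstituted ring olefin (the selectivity used in the citral-to-citronellal hydrogenation), and in rigid trans-fused 16 the axial C10 methyl covers the β-face at C8 and C6, so both hydrogens add syn from the α-face and leave the isopropyl group β (equatorial); the olefin was kept until now because the cis-fused compounds expose the opposite face and because an isopropyl group next to a ketone has too weak an equatorial preference to be corrected by equilibration.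

Step 11
Reactants: 17 eudesm-3-en-6-one
Product: 18 (5R,6R,7S,10R)-eudesm-3-en-6β-ol (axial hydroxyl)
Conditions: L-Selectride, THF, −78 → 0 °C; NaOH, H2O2, 0 °C
Reagents that add atoms: none
Why: Bulky-hydride (L-Selectride) ketone reduction under steric approach control: the axial trajectory on the β-face is closed by the syn-axial C10 methyl, so hydride enters equatorially from the α-face and gives the axial 6β-alcohol without touching C5 or C7.

Step 12
Reactants: 19 p-coumaric acid
Product: 21 (E)-3-[4-(tert-butyldimethylsilyloxy)phenyl]acrylic acid, via bis-silyl derivative 20 (not isolated)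
Conditions: TBSCl, imidazole, DMF, rt; then AcOH/THF/H2O, rt
Reagents that add atoms: tert-butyldimethylsilyl chloride, CC(C)(C)[Si](C)(C)Cl
Why: Silylation of phenol and acid followed by selective hydrolysis of the far more labile silyl ester leaves only the phenol masked, which prevents self-acylation in step 13.

Step 13
Reactants: 18 eudesm-3-en-6β-ol; 21 O-silylated p-coumaric acid
Product: 23 eudesm-3-en-6β-yl (E)-4-(tert-butyldimethylsilyloxy)cinnamate, via mixed anhydride 22 (not isolated)
Conditions: 2,4,6-trichlorobenzoyl chloride, Et3N, THF, rt; then 18, DMAP, toluene, 80 °C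
Reagents that add atoms: none
Why: Yamaguchi esterification: the mixed anhydride and the acylpyridinium ion derived from it are reactive enough for the hindered axial 6β-hydroxyl, the C6–O bond is not touched so C6 keeps its configuration, and the E-cinnamate olefin is unaffected.

Step 14
Reactants: 23 silylated ester
Product: 24 target, (5R,6R,7S,10R)-eudesm-3-en-6β-yl (E)-p-coumarate
Conditions: TBAF, AcOH, THF, 0 °C
Reagents that add atoms: none
Why: Buffered fluoride cleavage of an aryl silyl ether is fast at 0 °C, and the acetic acid buffer keeps the medium too weakly basic to attack the cinnamate ester or move the C3=C4 olefin.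

Compound list
1 | isovaleraldehyde | CC(C)CC=O | starting material
2 | (E)-N-cyclohexyl-3-methylbutan-1-imine | CC(C)C/C=N/C1CCCCC1 | intermediate
3 | acetaldehyde | CC=O | starting material
4 | lithiated imine (lithium aza-enolate of 2) | [Li+].CC(C)C=C[N-]C1CCCCC1 | intermediate
5 | N-cyclohexyl-3-hydroxy-2-isopropylbutan-1-imine (mixture of diastereomers) | CC(O)C(C(C)C)/C=N/C1CCCCC1 | intermediate
6 | (E)-2-isopropylbut-2-enal | C/C=C(/C=O)C(C)C | intermediate
7 | (1E)-1-(tert-butyldimethylsilyloxy)-2-isopropylbuta-1,3-diene | C=C/C(C(C)C)=C/O[Si](C)(C)C(C)(C)C | intermediate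
8 | 3-methylcyclohex-2-en-1-one | CC1=CC(=O)CCC1 | starting material
9 | (5R,6R,10R)-6α-(tert-butyldimethylsilyloxy)-5βH-15-noreudesm-7-en-4-one | O=C1CCC[C@]2(C)CC=C(C(C)C)[C@H](O[Si](C)(C)C(C)(C)C)[C@H]12 | intermediate
10 | potassium C3–C4 enolate of 9 | [K+].[O-]C1=CCC[C@]2(C)CC=C(C(C)C)[C@H](O[Si](C)(C)C(C)(C)C)[C@H]12 | intermediate
11 | 6α-(tert-butyldimethylsilyloxy)-5βH-15-noreudesma-3,7-dien-4-yl triflate | O=S(=O)(OC1=CCC[C@]2(C)CC=C(C(C)C)[C@H](O[Si](C)(C)C(C)(C)C)[C@H]12)C(F)(F)F | intermediate
12 | 6α-(tert-butyldimethylsilyloxy)-5βH-eudesma-3,7-diene | CC1=CCC[C@]2(C)CC=C(C(C)C)[C@H](O[Si](C)(C)C(C)(C)C)[C@H]12 | intermediate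
13 | 5βH-eudesma-3,7-dien-6α-ol | CC1=CCC[C@]2(C)CC=C(C(C)C)[C@H](O)[C@H]12 | intermediate
14 | (5S,10R)-5βH-eudesma-3,7-dien-6-one | CC1=CCC[C@]2(C)CC=C(C(C)C)C(=O)[C@H]12 | intermediate
15 | potassium eudesma-3,5,7-trien-6-olate | [K+].CC1=CCC[C@]2(C)CC=C(C(C)C)C([O-])=C12 | intermediate
16 | (5R,10R)-5αH-eudesma-3,7-dien-6-one | CC1=CCC[C@]2(C)CC=C(C(C)C)C(=O)[C@@H]12 | intermediate
17 | (5R,7S,10R)-eudesm-3-en-6-one | CC1=CCC[C@]2(C)CC[C@@H](C(C)C)C(=O)[C@@H]12 | intermediate
18 | (5R,6R,7S,10R)-eudesm-3-en-6β-ol | CC1=CCC[C@]2(C)CC[C@@H](C(C)C)[C@@H](O)[C@@H]12 | intermediate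
19 | p-coumaric acid | O=C(O)/C=C/c1ccc(O)cc1 | starting material
20 | tert-butyldimethylsilyl (E)-4-(tert-butyldimethylsilyloxy)cinnamate | CC(C)(C)[Si](C)(C)OC(=O)/C=C/c1ccc(O[Si](C)(C)C(C)(C)C)cc1 | intermediate
21 | (E)-4-(tert-butyldimethylsilyloxy)cinnamic acid | O=C(O)/C=C/c1ccc(O[Si](C)(C)C(C)(C)C)cc1 | intermediate
22 | (E)-4-(tert-butyldimethylsilyloxy)cinnamic 2,4,6-trichlorobenzoic anhydride | O=C(OC(=O)c1c(Cl)cc(Cl)cc1Cl)/C=C/c1ccc(O[Si](C)(C)C(C)(C)C)cc1 | intermediate
23 | eudesm-3-en-6β-yl (E)-4-(tert-butyldimethylsilyloxy)cinnamate | CC1=CCC[C@]2(C)CC[C@@H](C(C)C)[C@@H](OC(=O)/C=C/c3ccc(O[Si](C)(C)C(C)(C)C)cc3)[C@@H]12 | intermediate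
24 | (5R,6R,7S,10R)-eudesm-3-en-6β-yl (E)-p-coumarate | CC1=CCC[C@]2(C)CC[C@@H](C(C)C)[C@@H](OC(=O)/C=C/c3ccc(O)cc3)[C@@H]12 | target

Total step count: 14. Longest linear sequence: 13 (steps 1–11, 13 and 14); step 12 is a one-step side branch.

Steps most likely to fail

Step 4. The hindered enone may not turn over on the chiral catalyst. The strong acid may consume the diene or strip silanol from the adduct. The catalyst may also discriminate poorly between the two faces at C10. The fallback separates bond formation from absolute control and sets out from 7 and 8. They are combined under the achiral mixed Lewis acid AlBr3/AlMe3 (toluene/CH2Cl2, −5 °C → rt), a known promoter for Diels–Alder additions of hindered silyloxydienes to 3-methylcyclohex-2-enone. This should give the racemic endo adduct, that is 9 together with the mirror-image adduct F1. The enantiomers are then separated by preparative chromatography on a polysaccharide chiral stationary phase, and the route is rejoined at 9.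

Step 9. The trienolate may be protonated at C3 or on the methyl-bearing face, and the labile β,γ-unsaturated ketone may slip back into conjugation during isolation. The fallback never isolates such a ketone and sets out from 14.
- DBU (CH2Cl2, rt) moves the C3=C4 bond fully into conjugation to give the stable cross-conjugated eudesma-4,7-dien-6-one F2, in which C10 is the only stereocentre.
- H2 over Pd/C saturates only the trisubstituted C7=C8 bond, from the α-face, to give eudesm-4-en-6-one F3.
- Isopropenyl acetate with catalytic TsOH at reflux gives the extended dienol acetate 6-acetoxyeudesma-3,5-diene F4.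
- NaBH4 in EtOH/THF/H2O cleaves the acetate (the protocol known for turning steroidal 4-en-3-ones into 5-en-3-ols). The dienolate is protonated at C5, and the unconjugated ketone is trapped at once by hydride from the α-face.

The route is rejoined at 18, so steps 9–11 are bypassed.

Step 10. Hydrogen uptake may not stop at the conjugated bond. Palladium may move the C3=C4 bond into conjugation, or part of the reduction may run through an enol and erode C7. The fallback replaces surface hydrogenation by nucleophilic 1,4-hydride transfer, which cannot touch an isolated olefin, and sets out from 16. L-Selectride (1.05 equiv, THF, −78 °C) adds hydride to the unsubstituted β-carbon C8 and gives the lithium C6–C7 enolate F5. This is protonated at −78 °C with acetic acid in THF, axially on the α-face, and the route is rejoined at 17. C7 then rests on enolate protonation instead of syn addition, so a C7 epimer may have to be removed at the stage of 18.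

Further compounds
F1 | step 4 | (5S,6S,10S)-6-(tert-butyldimethylsilyloxy)-15-noreudesm-7-en-4-one (mirror image of 9) | O=C1CCC[C@@]2(C)CC=C(C(C)C)[C@@H](O[Si](C)(C)C(C)(C)C)[C@@H]12
F2 | step 9 | (10R)-eudesma-4,7-dien-6-one | CC1=C2C(=O)C(C(C)C)=CC[C@@]2(C)CCC1
F3 | step 9 | (7S,10R)-eudesm-4-en-6-one | CC1=C2C(=O)[C@H](C(C)C)CC[C@@]2(C)CCC1
F4 | step 9 | (7S,10R)-6-acetoxyeudesma-3,5-diene | CC1=CCC[C@]2(C)CC[C@@H](C(C)C)C(OC(C)=O)=C12
F5 | step 10 | lithium (5R,10R)-eudesma-3,6-dien-6-olate | [Li+].CC1=CCC[C@]2(C)CCC(C(C)C)=C([O-])[C@@H]12
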